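The benzene ring is numbered C1' (CH2 bridge), C2' (OH), C3' (prenyl), C4' (OH), C5' (acyl), C6' (OMe). Its neighbouring atoms C5' and C6' carry a ketone carbon and an oxygen, and both bonds, C6'–O and C5'–C(=O), are formed in one operation when a 3,5-dioxygenated benzyne inserts into the C–O bond of (R)-2-methylbutanoic acid, which delivers the stereocentre without Lewis acid. The precursor is a 2-(trimethylsilyl)aryl triflate bearing two methoxymethyl ethers. The phenol set free at C6' then relays a prenyl group to C3' (para-Claisen shift) and is methylated; the pyrone ring is attached last through a methylene at C1'.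

Key step: step 4

Assumption: (R)-2-methylbutanoic acid is bought in high enantiomeric purity; the spectator oxygens are protected as methoxymethyl ethers, not benzyl ethers, because mild acid removes them with the prenyl alkene already in place, whereas hydrogenolysis would reduce it.

Step 1
Reactants: 1 phloroglucinol (benzene-1,3,5-triol)
Product: 2 3,5-bis(methoxymethoxy)phenol
Conditions: MOMCl (2.0 equiv), i-Pr2NEt, DMF, 0 °C to rt; chromatography
Reagents that add atoms: chloromethyl methyl ether, COCCl
Why: Williamson-type O-alkylation of three equivalent phenols is statistical, so two equivalents of the chloride should make the bis-ether the main fraction, separable from mono- and tris-ether (the mono-ether can be alkylated again).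

Step 2
Reactants: 2 3,5-bis(methoxymethoxy)phenol
Product: 3 2-bromo-3,5-bis(methoxymethoxy)phenol
Conditions: NBS (1.0 equiv), i-Pr2NH (10 mol%), CH2Cl2, −78 to 0 °C
Reagents that add atoms: N-bromosuccinimide, O=C1CCC(=O)N1Br
Why: Electrophilic aromatic bromination in which amine-mediated, hydrogen-bond-guided delivery of bromine favours the two equivalent positions ortho to the hydroxyl over the more hindered carbon flanked by two acetal ethers.

Step 3
Reactants: 3 2-bromo-3,5-bis(methoxymethoxy)phenol
Product: 7 3,5-bis(methoxymethoxy)-2-(trimethylsilyl)phenyl trifluoromethanesulfonate, via O-silyl ether 4 (not isolated), via aryllithium 5 (not isolated), via lithium 2-silylphenolate 6 (not isolated)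
Conditions: (Me3Si)2NH, THF, 65 °C, then evaporate; n-BuLi, THF, −100 to −78 °C; Tf2O, −100 °C to rt
Reagents that add atoms: hexamethyldisilazane, C[Si](C)(C)N[Si](C)(C)C; trifluoromethanesulfonic anhydride, O=S(=O)(OS(=O)(=O)C(F)(F)F)C(F)(F)F
Why: O-silylation, bromine–lithium exchange and retro-Brook 1,3 O-to-C silyl migration give the lithium phenolate, which is trapped as the triflate; exchange at −100 °C is far faster than ether-directed deprotonation, so the acetal ethers are not touched.

Step 4
Reactants: 7 3,5-bis(methoxymethoxy)-2-(trimethylsilyl)phenyl trifluoromethanesulfonate; 8 (R)-2-methylbutanoic acid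
Product: 11 (2R)-1-[2-hydroxy-4,6-bis(methoxymethoxy)phenyl]-2-methylbutan-1-one, via caesium (R)-2-methylbutanoate 9 (not isolated), via 3,5-bis(methoxymethoxy)benzyne 10 (not isolated)
Conditions: 8 (2 equiv), Cs2CO3 (1 equiv), MeOH, rt, then evaporate and dry; 7 (1 equiv), CsF (3 equiv), THF, 110 °C, sealed tube; cold 0.5 M HCl work-up
Reagents that add atoms: none
Why: Fluoride removes the silyl group of 7 with loss of triflate to give aryne 10, whose triple bond is polarised by the acetal oxygen beside it (future O4'), so that carboxylate 9 adds through oxygen at the remote aryne carbon (future C6') and the negative charge appears at the carbon next to that oxygen (future C5'). This aryl anion attacks the neighbouring ester carbonyl through a four-membered transition state and the adduct opens to the caesium phenolate of the ortho-hydroxyaryl ketone, a net 1,3 O-to-C acyl shift that forms C6'–O and C5'–C(=O) in one operation. The closest known reaction type is the fluoride-mediated insertion of arynes from 2-silylaryl triflates into the C–O bond of carboxylic acids, an anionic Fries-type acyl transfer, of which an alpha-branched aliphatic acid is a demanding case. No ring closes and no stereocentre is created: the R centre is brought in by 8 and should survive, since a carboxylate does not enolise and the acyl shift leaves the alpha carbon untouched. The step needs regioselective addition to the unsymmetrical aryne, secured by the inductive effect of the oxygen flanking the triple bond, and acyl transfer faster than protonation of the aryl anion, secured by the preformed caesium salt in dry aprotic solvent with no O–H acid present.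

Step 5
Reactants: 11 (2R)-1-[2-hydroxy-4,6-bis(methoxymethoxy)phenyl]-2-methylbutan-1-one; 12 prenyl bromide (1-bromo-3-methylbut-2-ene)
Product: 13 (2R)-1-{2,4-bis(methoxymethoxy)-6-[(3-methylbut-2-en-1-yl)oxy]phenyl}-2-methylbutan-1-one
Conditions: K2CO3, DMF, rt
Reagents that add atoms: none
Why: Williamson ether synthesis (SN2 at the primary allylic bromide) on the only free phenol; carbonate is much too weak to enolise the hindered aryl ketone, so the R centre is not at risk.

Step 6
Reactants: 13 (2R)-1-{2,4-bis(methoxymethoxy)-6-[(3-methylbut-2-en-1-yl)oxy]phenyl}-2-methylbutan-1-one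
Product: 15 (2R)-1-[6-hydroxy-2,4-bis(methoxymethoxy)-3-(3-methylbut-2-en-1-yl)phenyl]-2-methylbutan-1-one, via ortho-dienone 14 (not isolated)
Conditions: Eu(fod)3 (10 mol%; fod = 6,6,7,7,8,8,8-heptafluoro-2,2-dimethyloctane-3,5-dionate), NaHCO3, CHCl3, 60 °C
Reagents that add atoms: none
Why: Lewis acid-catalysed para-Claisen (Claisen–Cope) rearrangement, in which chelation of europium between the ketone and ether oxygens accelerates the first [3,3] shift to ortho-dienone 14 (1,1-dimethylallyl at C1'), a second [3,3] shift carries the group, again as a normal prenyl unit, to C3' (para to O6'), and enolisation gives the phenol; the sp3 ring carbon of 14 is transient, so no stereocentre remains, and the buffered conditions should not enolise the R centre.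

Step 7
Reactants: 15 (2R)-1-[6-hydroxy-2,4-bis(methoxymethoxy)-3-(3-methylbut-2-en-1-yl)phenyl]-2-methylbutan-1-one
Product: 16 (2R)-1-[6-methoxy-2,4-bis(methoxymethoxy)-3-(3-methylbut-2-en-1-yl)phenyl]-2-methylbutan-1-one
Conditions: MeI, K2CO3, acetone, 56 °C
Reagents that add atoms: iodomethane, CI
Why: Williamson O-methylation of the single, ketone-chelated phenol freed by the rearrangement, which is the C6' oxygen made in the key step.

Step 8
Reactants: 16 (2R)-1-[6-methoxy-2,4-bis(methoxymethoxy)-3-(3-methylbut-2-en-1-yl)phenyl]-2-methylbutan-1-one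
Product: 17 (2R)-1-[2,4-dihydroxy-6-methoxy-3-(3-methylbut-2-en-1-yl)phenyl]-2-methylbutan-1-one
Conditions: 3 M HCl (aq), MeOH, rt
Reagents that add atoms: none
Why: Acid-catalysed acetal cleavage (transacetalisation of both methoxymethyl ethers to methanol) proceeds in dilute acid at room temperature, conditions under which an ortho-prenylphenol should not yet cyclise to a chroman and the methyl ether and ketone are inert.

Step 9
Reactants: 18 pentan-3-one
Product: 20 trimethyl(pent-2-en-3-yloxy)silane, via lithium enolate 19 (not isolated)
Conditions: LiN(i-Pr)2, THF, −78 °C; Me3SiCl, −78 °C to rt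
Reagents that add atoms: chlorotrimethylsilane, C[Si](C)(C)Cl
Why: Enolate formation and O-silylation (silyl enol ether synthesis); the ketone is symmetric, so only one regioisomer can form and the double-bond geometry is lost in the next step.

Step 10
Reactants: 20 trimethyl(pent-2-en-3-yloxy)silane
Product: 22 6-ethyl-4-hydroxy-5-methyl-2H-pyran-2-one, via 4-methyl-3,5-dioxoheptanoyl chloride 21 (not isolated)
Conditions: ClC(O)CH2C(O)Cl, Et2O, −78 °C to rt; aqueous work-up
Reagents that add atoms: malonyl dichloride, O=C(Cl)CC(=O)Cl
Why: C-acylation of the silyl enol ether by one acid chloride group gives 21, whose enol oxygen closes the six-membered lactone on the second acid chloride (acylative lactonisation), and tautomerisation gives the 4-hydroxy-2-pyranone, a known pyranone synthesis from silyl enol ethers.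

Step 11
Reactants: 22 6-ethyl-4-hydroxy-5-methyl-2H-pyran-2-one; 17 (2R)-1-[2,4-dihydroxy-6-methoxy-3-(3-methylbut-2-en-1-yl)phenyl]-2-methylbutan-1-one
Product: 25 6-ethyl-4-hydroxy-3-{[2,4-dihydroxy-6-methoxy-3-(3-methylbut-2-en-1-yl)-5-[(2R)-2-methylbutanoyl]phenyl]methyl}-5-methyl-2H-pyran-2-one (target), via Mannich base hydroiodide 23 (not isolated), via 3-methylidenepyran-2,4-dione 24 (not isolated)
Conditions: 22, CH2=NMe2+ I− (1.0 equiv), CHCl3, rt; then 17 (0.9 equiv), 60 °C
Reagents that add atoms: N,N-dimethylmethyleneiminium iodide, C=[N+](C)C.[I-]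
Why: Mannich aminomethylation at C3, the only nucleophilic carbon of 22, gives 23, which loses dimethylamine on warming to Michael acceptor 24; Friedel–Crafts-type conjugate addition of the single unsubstituted ring carbon of 17 (C1', activated by O2', O4' and O6') and re-enolisation to the 4-hydroxypyranone give the methylene bridge, and 22 is fully converted to 23 first so that no free pyranone is left to dimerise.

Compound list
1 | phloroglucinol (benzene-1,3,5-triol) | Oc1cc(O)cc(O)c1 | starting material
2 | 3,5-bis(methoxymethoxy)phenol | COCOc1cc(O)cc(OCOC)c1 | intermediate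
3 | 2-bromo-3,5-bis(methoxymethoxy)phenol | COCOc1cc(O)c(Br)c(OCOC)c1 | intermediate
4 | [2-bromo-3,5-bis(methoxymethoxy)phenoxy]trimethylsilane | COCOc1cc(O[Si](C)(C)C)c(Br)c(OCOC)c1 | intermediate (not isolated)
5 | [2-lithio-3,5-bis(methoxymethoxy)phenoxy]trimethylsilane | COCOc1cc(O[Si](C)(C)C)c([Li])c(OCOC)c1 | intermediate (not isolated)
6 | lithium 3,5-bis(methoxymethoxy)-2-(trimethylsilyl)phenolate | COCOc1cc([O-])c([Si](C)(C)C)c(OCOC)c1.[Li+] | intermediate (not isolated)
7 | 3,5-bis(methoxymethoxy)-2-(trimethylsilyl)phenyl trifluoromethanesulfonate | COCOc1cc(OS(=O)(=O)C(F)(F)F)c([Si](C)(C)C)c(OCOC)c1 | intermediate (key-step precursor)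
8 | (R)-2-methylbutanoic acid | CC[C@@H](C)C(=O)O | starting material
9 | caesium (R)-2-methylbutanoate | CC[C@@H](C)C(=O)[O-].[Cs+] | intermediate (not isolated)
10 | 3,5-bis(methoxymethoxy)benzyne | COCOC1=CC(OCOC)=CC#C1 | intermediate (not isolated)
11 | (2R)-1-[2-hydroxy-4,6-bis(methoxymethoxy)phenyl]-2-methylbutan-1-one | CC[C@@H](C)C(=O)c1c(O)cc(OCOC)cc1OCOC | intermediate (key-step product)
12 | prenyl bromide (1-bromo-3-methylbut-2-ene) | CC(C)=CCBr | starting material
13 | (2R)-1-{2,4-bis(methoxymethoxy)-6-[(3-methylbut-2-en-1-yl)oxy]phenyl}-2-methylbutan-1-one | CC[C@@H](C)C(=O)c1c(OCC=C(C)C)cc(OCOC)cc1OCOC | intermediate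
14 | 3,5-bis(methoxymethoxy)-6-(2-methylbut-3-en-2-yl)-2-[(2R)-2-methylbutanoyl]cyclohexa-2,4-dien-1-one (ring sp3 carbon uncontrolled) | CC[C@@H](C)C(=O)C1=C(OCOC)C=C(OCOC)C(C(C)(C)C=C)C1=O | intermediate (not isolated)
15 | (2R)-1-[6-hydroxy-2,4-bis(methoxymethoxy)-3-(3-methylbut-2-en-1-yl)phenyl]-2-methylbutan-1-one | CC[C@@H](C)C(=O)c1c(O)cc(OCOC)c(CC=C(C)C)c1OCOC | intermediate
16 | (2R)-1-[6-methoxy-2,4-bis(methoxymethoxy)-3-(3-methylbut-2-en-1-yl)phenyl]-2-methylbutan-1-one | CC[C@@H](C)C(=O)c1c(OC)cc(OCOC)c(CC=C(C)C)c1OCOC | intermediate
17 | (2R)-1-[2,4-dihydroxy-6-methoxy-3-(3-methylbut-2-en-1-yl)phenyl]-2-methylbutan-1-one | CC[C@@H](C)C(=O)c1c(OC)cc(O)c(CC=C(C)C)c1O | intermediate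
18 | pentan-3-one | CCC(=O)CC | starting material
19 | lithium pent-2-en-3-olate | CC=C(CC)[O-].[Li+] | intermediate (not isolated)
20 | trimethyl(pent-2-en-3-yloxy)silane (mixture of geometric isomers) | CC=C(CC)O[Si](C)(C)C | intermediate
21 | 4-methyl-3,5-dioxoheptanoyl chloride (racemic, enolisable) | CCC(=O)C(C)C(=O)CC(=O)Cl | intermediate (not isolated)
22 | 6-ethyl-4-hydroxy-5-methyl-2H-pyran-2-one | CCc1oc(=O)cc(O)c1C | intermediate
23 | 3-[(dimethylamino)methyl]-6-ethyl-4-hydroxy-5-methyl-2H-pyran-2-one hydroiodide | CCc1oc(=O)c(C[NH+](C)C)c(O)c1C.[I-] | intermediate (not isolated)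
24 | 6-ethyl-5-methyl-3-methylidene-2H-pyran-2,4(3H)-dione | CCC1=C(C)C(=O)C(=C)C(=O)O1 | intermediate (not isolated)
25 | 6-ethyl-4-hydroxy-3-{[2,4-dihydroxy-6-methoxy-3-(3-methylbut-2-en-1-yl)-5-[(2R)-2-methylbutanoyl]phenyl]methyl}-5-methyl-2H-pyran-2-one | CCc1oc(=O)c(Cc2c(O)c(CC=C(C)C)c(O)c(C(=O)[C@H](C)CC)c2OC)c(O)c1C | target

Total step count: 11. Longest linear sequence: 9 steps (steps 1 to 8 and step 11, from phloroglucinol); the pyranone branch is steps 9 and 10.

Steps most likely to fail

Step 4. The aryl anion may be protonated before it reaches the hindered, alpha-branched ester carbonyl, which would leave the aryl ester. The product phenolate may also be arylated by a second aryne, and the alpha centre may erode at the temperature required; the enantiomeric purity of 11 should therefore be checked before going on. The fallback makes the same C5'–C(=O) bond by an anionic Fries-type shift at low temperature. It sets out from bromophenol 3 and acid 8: esterification (DCC, catalytic DMAP, CH2Cl2, 0 °C) would give 2-bromo-3,5-bis(methoxymethoxy)phenyl (2R)-2-methylbutanoate F1. Bromine–lithium exchange on F1 (t-BuLi, 2 equiv, THF, −100 °C) would generate the ortho-acyloxy aryllithium, whose 1,3 O-to-C acyl migration and acidic work-up return to ketone 11.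

Step 6. The first sigmatropic shift may end with enolisation of the ortho-dienone, leaving a 1,1-dimethylallyl group at C1'. The Lewis acid may also ionise the allyl ether, leading to 1,3-shift or chroman products, and chelation may promote slow enolisation of the ketone. The fallback replaces the intramolecular relay by intermolecular C-alkylation and sets out from 11. Methylation (MeI, K2CO3, acetone) would give (2R)-1-[2-methoxy-4,6-bis(methoxymethoxy)phenyl]-2-methylbutan-1-one F2, and acetal cleavage (HCl, MeOH, rt) would give (2R)-1-(2,4-dihydroxy-6-methoxyphenyl)-2-methylbutan-1-one F3. C-prenylation of the dianion of F3 with 12 (aqueous KOH, 0 °C to rt), at the carbon flanked by the two phenoxide oxygens, returns to 17; the cost would be chromatographic separation from C1'-alkylated, O-alkylated and doubly alkylated material.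

Step 11. The methylidene compound 24 may be consumed by any remaining pyranone to give a methylene-bis-pyranone, or by hetero-Diels–Alder addition to the prenyl alkene, and the crowded C1' may add too slowly. The fallback reverses the roles of the partners and sets out from 17. Aminomethylation at C1' with the same iminium iodide (MeCN, rt) would give (2R)-1-{3-[(dimethylamino)methyl]-4,6-dihydroxy-2-methoxy-5-(3-methylbut-2-en-1-yl)phenyl}-2-methylbutan-1-one F4. Heating F4 with pyranone 22 (dioxane, 80 °C) would release the ortho-quinone methide of the benzene ring, which the nucleophilic C3 of 22 traps by Michael addition to give 25.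

Further compounds
F1 | step 4 | 2-bromo-3,5-bis(methoxymethoxy)phenyl (2R)-2-methylbutanoate | CC[C@@H](C)C(=O)Oc1cc(OCOC)cc(OCOC)c1Br
F2 | step 6 | (2R)-1-[2-methoxy-4,6-bis(methoxymethoxy)phenyl]-2-methylbutan-1-one | CC[C@@H](C)C(=O)c1c(OC)cc(OCOC)cc1OCOC
F3 | step 6 | (2R)-1-(2,4-dihydroxy-6-methoxyphenyl)-2-methylbutan-1-one | CC[C@@H](C)C(=O)c1c(OC)cc(O)cc1O
F4 | step 11 | (2R)-1-{3-[(dimethylamino)methyl]-4,6-dihydroxy-2-methoxy-5-(3-methylbut-2-en-1-yl)phenyl}-2-methylbutan-1-one | CC[C@@H](C)C(=O)c1c(OC)c(CN(C)C)c(O)c(CC=C(C)C)c1O
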